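(Readings and results are calculated from invented constants; scatter was added.)

Time is my starting point: I take what becomes of a portion of free monomer to depend on the minutes it spends in the flask, measured against a clock you can read from Wednesday's run, which has the same charge as the set-ups here (41 mM, 0.6 mol%).

in all of them: initiator 0.6 mol%
- Wednesday's: free monomer 41 mM; run made earlier
- Tuesday's: free monomer 57 mM; run made earlier
- Monday's: free monomer 90 mM; run made earlier
- winter: free monomer 41 mM; one stirred flow tank at steady state, fed with the mixture as stated, mean residence time 50 min
- noon: free monomer 41 mM (fed, over 40.0 min); a stirred flask in which free monomer is dosed at a steady rate over 40.0 min without added volume, worked up at 50 min; time 50 min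
- dawn: free monomer 41 mM; a closed flask charged with all of it at once and left for 50 min; time 50 min

| run | time / min | monomer in chains / % | free monomer / % |
|---|---|---|---|
| Wednesday's | 4.00 | 10 | 94 |
| Wednesday's | 8.00 | 19 | 85 |
| Wednesday's | 15.0 | 29 | 68 |
| Wednesday's | 25.0 | 45 | 55 |
| Wednesday's | 50.0 | 72 | 27 |
| Tuesday's | 3.00 | 6 | 94 |
| Tuesday's | 6.00 | 14 | 86 |
| Tuesday's | 12.0 | 31 | 67 |
| Tuesday's | 20.0 | 53 | 47 |
| Tuesday's | 40.0 | 75 | 19 |
| Monday's | 3.00 | 13 | 89 |
| Monday's | 6.00 | 27 | 76 |
| Monday's | 12.0 | 50 | 52 |
| Monday's | 20.0 | 68 | 30 |
| Monday's | 40.0 | 90 | 12 |

(readings scatter by 2 percentage points)

- the set-up with the highest amount of monomer in chains at the outlet or at the end, in percent of the free monomer put in ("none" if the first two lie within 2 percentage points) (winter / noon / dawn / none)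
- amount of monomer in chains at the outlet or at the end, in percent of the free monomer put in, winter
- amount of monomer in chains at the outlet or at the end, in percent of the free monomer put in, noon
- amount of monomer in chains at the outlet or at the end, in percent of the free monomer put in, dawn

- the stated concentrations are those of everything mixed, before any reaction; amounts are the same in each set-up
- the feed brings no volume worth counting
- the earlier runs were made in a closed, stirred flask

Late in Wednesday's run, free monomer fell from 55% to 27% of the charge between 25.0 min and 50.0 min. If a steady fraction goes each minute (pseudo-first-order), that gives 35.1 min: call it the growth time, the minutes in which free monomer falls by a factor e.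

Each reading is good to 2 percentage points, so this time is itself a reading and carries that scatter. The second time is how long a portion stays in the flask, and their ratio is my whole reckoning. In dawn a portion stays 50 min, which is longer than the growth time, so I expect 75.9% in chains. The winter tank has the same stay on average, but it is mixed, so the fraction left is one over one plus the ratio, and I expect 58.7%. In noon the portions stay 30.0 min on average; averaging over the feed gives 55.1%. That assumes noon grows on the same clock, so when you repeat noon, watch the fraction of free monomer lost per minute after the feed ends.

The forecast, with figures of its own that differ from mine, gave 55% for winter, 51% for noon, “assuming initiator is charged at the start”, and 73% for dawn, and chose dawn.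

The flask gives 60.9% for winter, 18.4% for noon and 73.6% for dawn, so the best is dawn.

    free monomer + initiator → living end + monomer in chains (k = 6.22 M⁻¹ min⁻¹)
    free monomer + living end → monomer in chains + living end, rate k2*[living end]*[free monomer] (k = 249 M⁻¹ min⁻¹)
    2 initiator → spent initiator (k = 1540 M⁻¹ min⁻¹)

Noon lies 37 points under my figure, so its clock is not 35.1 min. Living ends stood at 0.0303 mM in noon against 0.113 mM in dawn, and the growth time goes inversely with them, which stretches noon's to 131 min. The largest single effect on the gap between noon and dawn is initiator pairing off into spent initiator: without that step the gap narrows from 55 points to 18 points. Carried from 81.6% free monomer at 50.0 min to 3.0 h, the stretched time gives 30.4%, and noon left that long holds 30.6%.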